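The numbers in the tables were generated by integration for substances that don't exist; scatter was added.

I read both flasks at 20 h, and I reckon the target in each as the share of used substrate that became target, less a correction for target lost again.

| flask | substrate | coupling partner | temperature | remark | time |
|---|---|---|---|---|---|
| noon | 0.92 M | 3 M | −35 °C | run made earlier |  |
| dawn | 1.8 M | 3 M | −20 °C | run made earlier |  |
| dusk | 2 M | 1.8 M | −35 °C | run made earlier |  |
| cedar | 2.0 M | 3.00 M | −20 °C |  | 20 h |
| maple | 1.2 M | 0.800 M | −20 °C |  | 20 h |

| run | time / h | target / % | substrate / % |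
|---|---|---|---|
| noon | 2.00 | 1.1 | 94.0 |
| noon | 6.00 | 3.5 | 83.3 |
| noon | 12.0 | 5.9 | 69.9 |
| noon | 15.0 | 7.2 | 64.4 |
| noon | 25.0 | 9.7 | 48.8 |
| noon | 30.0 | 10.5 | 42.7 |
| noon | 40.0 | 11.2 | 32.9 |
| dawn | 3.00 | 11.3 | 51.8 |
| dawn | 6.00 | 15.3 | 29.5 |
| dawn | 8.00 | 15.1 | 21.2 |
| dawn | 12.0 | 14.4 | 11.2 |
| dawn | 15.0 | 13.2 | 7.4 |
| dawn | 20.0 | 10.3 | 4.0 |
| dusk | 8.00 | 4.5 | 85.0 |
| dusk | 15.0 | 8.4 | 74.8 |
| dusk | 25.0 | 12.1 | 63.0 |
| dusk | 30.0 | 13.8 | 58.0 |
| dusk | 40.0 | 16.2 | 49.5 |

(each reading ± 0.3 percentage points)

- which of the two ends with the higher amount of target, in percent of the substrate charged ("neither" if they lie within 2 percentage points) (cedar / maple / neither)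
- target at the end, in percent of the substrate charged, cedar
- target at the end, in percent of the substrate charged, maple

- a reading or a percentage of target counts all its forms, free or not

At 15.0 h the cold runs show a share of 20.2 % at 3 M partner and 33.3 % at 1.8 M, so the share is higher with less partner. I therefore give substrate two exits, one to target and one with partner. The dawn run, at the temperature of both flasks, has used 48.2 % of its substrate by 3.00 h and shows 11.3 % target, a share of 23.4 %. That gives 1.09 L mol⁻¹, the branching number, meaning the partner exit over the target exit per unit of [coupling partner], a selectivity factor. The share is one over one plus this number times [coupling partner].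

Dawn loses substrate at 0.219 h⁻¹, so its target exit is 0.0514 h⁻¹. Its target stands nearly flat around 8.00 h, so I set loss equal to making there, 0.0722 h⁻¹ at about 1.91 M partner, which is 0.0377 L mol⁻¹ h⁻¹ per unit of partner.

For maple I guess that [coupling partner] averages half its charge, 0.400 M. The share is then 69.7 %, and 77.1 % of the substrate is used, so 53.7 % is made. The target made follows the substrate used, and that first-order curve runs steepest at the start, so its mean over the time is 61.9 % of the end amount. The correction is then 18.7 % of what is made, leaving 43.7 %.

The weak link is the guessed partner. The two consuming paths take 0.401 M, which makes the mean 0.599 M, above my guess. A higher mean spends more partner, so the consistent value lies between, and I take 0.500 M. With the same mean for the target made, maple then gives 39.5 %. Cedar is close to dawn in its charge, so I take dawn's 10.3 % at that time for it.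

The forecast says maple, with 12 % in cedar and 39 % in maple, holding that “the low partner level suppresses both the side reaction and target loss”.

The flasks give 12.1 % in cedar and 42.9 % in maple, so maple ends higher.

    coupling partner + target → over-reaction product (k = 0.0608 L mol⁻¹ h⁻¹, Ea = 73.0 kJ mol⁻¹)
    crystals ⇌ target, rate k2*(cs2 - [target]) while solid is left; crystals form when [target] > cs2 (solubility = 1.20 M, k = 6.71 h⁻¹)
    coupling partner + intermediate A ⇌ intermediate B (K = 0.377 L mol⁻¹, k = 0.0963 L mol⁻¹ h⁻¹, Ea = 51.0 kJ mol⁻¹, ΔH = −14.0 kJ mol⁻¹)
    substrate → target (k = 0.0676 h⁻¹, Ea = 76.0 kJ mol⁻¹)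
    substrate + coupling partner → intermediate A (k = 0.0595 L mol⁻¹ h⁻¹, Ea = 67.0 kJ mol⁻¹)
    2 substrate → self-condensation product (k = 1.06 × 10⁻⁴ L mol⁻¹ h⁻¹, Ea = 79.0 kJ mol⁻¹)
    (constants at −20 °C)

In cedar, substrate is down to 16.5 % by 10.0 h, and after that target falls from 15.8 % to 12.1 % while over-reaction product climbs from 13.2 % to 22.9 %. In maple, 36.0 % substrate still stands at that time, and target rises from 34.7 % to 42.9 %. With maple's mean of charged and final partner, 0.532 M, the branching number sends 53.8 % of the charge through the target exit, against 57.7 % found as target plus over-reaction product. For the neighbour like cedar with 1.2 M partner, it gives 48.5 %. The computed flask holds 54.2 % in those two forms, of which 39.9 % is target.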